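## Retrosynthetic overview

1. Target ⇐ hydrogenolysis of all benzylic ethers ⇐ Steglich esterification of protected (2R,3R)-epigallocatechin with 4-O-benzylsyringic acid.
2. cis-Flavan-3-ol ⇐ asymmetric transfer hydrogenation with dynamic kinetic resolution of the racemic flavan-3-one (C2 and C3 set together).
3. Flavan-3-one ⇐ one-carbon ring expansion with 1,2-shift of the ring A carbon (TMSCHN2) of a 2-aryl-benzofuran-3(2H)-one; the five-membered O-heterocycle is made first and then enlarged to ring C.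
4. Benzofuranone ⇐ Friedel–Crafts closure of an α-aryloxy arylacetic acid ⇐ Jocic–Reeve union of the ring A phenol (resorcinol, meta C–H borylation/oxidation) with the ring B aldehyde and CHCl3.
5. Rings B and D both ⇐ p-cresol via 4-(benzyloxy)-3,5-dibromobenzaldehyde (Pd etherification with BnOH or MeOH).

Assumption: racemic intermediates are drawn without stereodescriptors, and simple alkylating or one-carbon reagents (benzyl halides, benzyl alcohol, methanol, chloroform, TMSCHN2) are given as reagents without numbers.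

## Route

Step 1
Reactants: 1 resorcinol
Product: 2 1,3-bis[(4-methylbenzyl)oxy]benzene
Conditions: 4-methylbenzyl bromide (2.2 equiv), K2CO3, DMF, 60 °C
Reagents that add atoms: 4-methylbenzyl bromide, Cc1ccc(CBr)cc1
Why: Williamson O-alkylation of both phenols; the 4-methylbenzyl group is used because every C–H of its ring has an ortho substituent, so the borylation in step 2 can only take the resorcinol C5–H.

Step 2
Reactants: 2 1,3-bis[(4-methylbenzyl)oxy]benzene
Product: 4 3,5-bis[(4-methylbenzyl)oxy]phenol, via pinacol arylboronate 3 (not isolated)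
Conditions: [Ir(OMe)(cod)]2 (1.5 mol%), dtbpy (3 mol%), B2pin2 (1.0 equiv), THF, 80 °C; then KHSO5 (as 2KHSO5·KHSO4·K2SO4), acetone/H2O, 0 °C to rt
Reagents that add atoms: bis(pinacolato)diboron, CC1(C)OB(OC1(C)C)B1OC(C)(C)C(C)(C)O1 (boryl group of 3); potassium peroxymonosulfate, [K+].[O-]S(=O)(=O)OO (phenol oxygen of 4)
Why: Sterically controlled Ir-catalysed aromatic C–H borylation takes the only C–H with no ortho substituent (C5, meta to both ethers), and peroxymonosulfate then oxidises the C–B bond to the phenol (one-pot borylation/oxidation).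

Step 3
Reactants: 5 p-cresol
Product: 8 3,5-dibromo-4-hydroxybenzaldehyde, via 2,6-dibromo-4-methylphenol 6 (not isolated), via 2,6-dibromo-4-(dibromomethyl)phenol 7 (not isolated)
Conditions: Br2 (4.1 equiv), o-dichlorobenzene, 35 °C then 155 °C; then H2O, 100 °C
Reagents that add atoms: bromine, BrBr; water, O
Why: Electrophilic bromination ortho to the hydroxyl is followed at high temperature by side-chain bromination through the para-quinone methide and hydrolysis of the benzal bromide (the industrial route to 3,5-disubstituted 4-hydroxybenzaldehydes).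

Step 4
Reactants: 8 3,5-dibromo-4-hydroxybenzaldehyde
Product: 9 4-(benzyloxy)-3,5-dibromobenzaldehyde
Conditions: BnBr (1.2 equiv), K2CO3, DMF, 60 °C
Reagents that add atoms: benzyl bromide, BrCc1ccccc1
Why: Williamson benzylation masks the acidic phenol and gives the common precursor of rings B and D.

Step 5
Reactants: 9 4-(benzyloxy)-3,5-dibromobenzaldehyde
Product: 10 3,4,5-tris(benzyloxy)benzaldehyde
Conditions: BnOH (3 equiv), [Pd(allyl)Cl]2 (2 mol%), RockPhos (6 mol%), Cs2CO3 (3 equiv), toluene, 90 °C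
Reagents that add atoms: benzyl alcohol, OCc1ccccc1
Why: Buchwald-type Pd-catalysed C–O cross-coupling of both aryl bromides with a primary alcohol, where the bulky biaryl phosphine favours C–O reductive elimination over β-hydride elimination and the carbonate base spares the aldehyde.

Step 6
Reactants: 10 3,4,5-tris(benzyloxy)benzaldehyde
Product: 11 racemic 2,2,2-trichloro-1-[3,4,5-tris(benzyloxy)phenyl]ethanol
Conditions: CHCl3 (4 equiv), DBU (1 equiv), neat, 0 °C to rt
Reagents that add atoms: chloroform, ClC(Cl)Cl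
Why: Amidine-promoted addition of the trichloromethyl anion to the aldehyde gives the trichloromethyl carbinol; it is left racemic because C2 is set later.

Step 7
Reactants: 11 racemic 2,2,2-trichloro-1-[3,4,5-tris(benzyloxy)phenyl]ethanol; 4 3,5-bis[(4-methylbenzyl)oxy]phenol
Product: 12 racemic 2-{3,5-bis[(4-methylbenzyl)oxy]phenoxy}-2-[3,4,5-tris(benzyloxy)phenyl]acetic acid
Conditions: 4 (1.5 equiv), powdered NaOH (5 equiv), DME, 0 °C to rt; then 1 M HCl
Reagents that add atoms: sodium hydroxide, [Na+].[OH-]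
Why: Jocic–Reeve reaction, in which the alkoxide closes to a gem-dichloro epoxide, the phenoxide of 4 opens it at the benzylic carbon and the acyl chloride is hydrolysed, so the O1–C2 bond and the C3 carboxyl arrive in one operation.

Step 8
Reactants: 12 racemic 2-{3,5-bis[(4-methylbenzyl)oxy]phenoxy}-2-[3,4,5-tris(benzyloxy)phenyl]acetic acid
Product: 13 racemic 4,6-bis[(4-methylbenzyl)oxy]-2-[3,4,5-tris(benzyloxy)phenyl]benzofuran-3(2H)-one
Conditions: (CF3CO)2O (1.5 equiv), CH2Cl2, 0 °C, argon; used crude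
Reagents that add atoms: none
Why: Intramolecular Friedel–Crafts acylation through the mixed trifluoroacetic anhydride at the doubly activated ortho carbon of ring A closes the five-membered benzofuranone; its C2 centre is racemic and labile, which is harmless here.

Step 9
Reactants: 13 racemic 4,6-bis[(4-methylbenzyl)oxy]-2-[3,4,5-tris(benzyloxy)phenyl]benzofuran-3(2H)-one
Product: 15 racemic 5,7-bis[(4-methylbenzyl)oxy]-2-[3,4,5-tris(benzyloxy)phenyl]chroman-3-one, via C4-silyl ketone 14 (not isolated)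
Conditions: TMSCHN2 (1.5 equiv), BF3·OEt2 (1.2 equiv), CH2Cl2, −78 to −30 °C; then 1 M HCl, THF, 0 °C
Reagents that add atoms: (trimethylsilyl)diazomethane, C[Si](C)(C)C=[N+]=[N-]
Why: Proposed new method: a Lewis-acid-promoted Tiffeneau–Demjanov-type one-carbon ring expansion not yet shown on 2-aryl-benzofuran-3(2H)-ones, in which the diazo carbon adds to the BF3-activated C3=O, the very electron-rich ring A carbon (alkoxy groups ortho and para) migrates with loss of N2 in preference to the electron-poor, more hindered α-aryloxy C2, the five-membered ring becomes ring C with the new carbon as C4, and the bulky C-silyl ketone resists a second insertion; the closest known reaction is the TMSCHN2/BF3·OEt2 homologation of aryl ketones such as 1-indanone to 2-tetralone, and no stereocentre is fixed because C2 stays epimerisable.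

Step 10
Reactants: 15 racemic 5,7-bis[(4-methylbenzyl)oxy]-2-[3,4,5-tris(benzyloxy)phenyl]chroman-3-one
Product: 16 (2R,3R)-5,7-bis[(4-methylbenzyl)oxy]-2-[3,4,5-tris(benzyloxy)phenyl]chroman-3-ol (2,3-cis)
Conditions: RuCl(p-cymene)[(R,R)-TsDPEN] (2 mol%), HCO2H/Et3N (5:2), DMF, 30 °C
Reagents that add atoms: none
Why: Proposed new method: Noyori–Ikariya asymmetric transfer hydrogenation under dynamic kinetic resolution, not yet shown on flavan-3-ones, in which C2–H (benzylic, α-oxy, α-keto) epimerises through the enol faster than reduction, the catalyst reduces only the (2R)-ketone and delivers hydride to the Si face of C3 anti to ring B, which sets C3 as R cis to the C2 aryl group and funnels the racemate into the (2R,3R)-alcohol; the closest known reaction is the transfer-hydrogenation dynamic kinetic resolution of 2-aryl cycloalkanones and 1-aryl-2-tetralones to cis alcohols.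

Step 11
Reactants: 9 4-(benzyloxy)-3,5-dibromobenzaldehyde
Product: 17 4-(benzyloxy)-3,5-dimethoxybenzaldehyde
Conditions: MeOH (6 equiv), Pd2(dba)3 (1.5 mol%), tBuBrettPhos (4 mol%), Cs2CO3 (3 equiv), 1,4-dioxane, 80 °C
Reagents that add atoms: methanol, CO
Why: Pd-catalysed methoxylation (Buchwald C–O coupling with methanol) of both aryl bromides installs the two methyl ethers of ring D on the benzyl-protected core.

Step 12
Reactants: 17 4-(benzyloxy)-3,5-dimethoxybenzaldehyde
Product: 18 4-(benzyloxy)-3,5-dimethoxybenzoic acid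
Conditions: NaClO2, NaH2PO4, 2-methyl-2-butene, t-BuOH/H2O, rt
Reagents that add atoms: sodium chlorite, [Na+].[O-]Cl=O
Why: Pinnick oxidation converts the aldehyde into the acid without attacking the electron-rich ring, the hypochlorous acid being trapped by the alkene.

Step 13
Reactants: 16 (2R,3R)-5,7-bis[(4-methylbenzyl)oxy]-2-[3,4,5-tris(benzyloxy)phenyl]chroman-3-ol; 18 4-(benzyloxy)-3,5-dimethoxybenzoic acid
Product: 19 (2R,3R)-5,7-bis[(4-methylbenzyl)oxy]-2-[3,4,5-tris(benzyloxy)phenyl]chroman-3-yl 4-(benzyloxy)-3,5-dimethoxybenzoate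
Conditions: EDC·HCl (1.5 equiv), DMAP (0.3 equiv), CH2Cl2, rt
Reagents that add atoms: none
Why: Steglich esterification acylates the axial C3 hydroxyl at oxygen, so both stereocentres are untouched.

Step 14
Reactants: 19 (2R,3R)-5,7-bis[(4-methylbenzyl)oxy]-2-[3,4,5-tris(benzyloxy)phenyl]chroman-3-yl 4-(benzyloxy)-3,5-dimethoxybenzoate
Product: 20 epigallocatechin 3-O-(3,5-di-O-methylgallate), (2R,3R)-5,7-dihydroxy-2-(3,4,5-trihydroxyphenyl)chroman-3-yl 4-hydroxy-3,5-dimethoxybenzoate
Conditions: H2 (1 atm), Pd(OH)2/C, THF/MeOH (1:1), rt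
Reagents that add atoms: none
Why: Hydrogenolysis cleaves the four benzyl and two 4-methylbenzyl ethers under neutral conditions that leave the methyl ethers, the ester and both stereocentres intact, as in the final step of benzyl-protected catechin gallate syntheses.

## Compound list

1 | resorcinol | Oc1cccc(O)c1 | starting material
2 | 1,3-bis[(4-methylbenzyl)oxy]benzene | Cc1ccc(COc2cccc(OCc3ccc(C)cc3)c2)cc1 | intermediate
3 | 2-{3,5-bis[(4-methylbenzyl)oxy]phenyl}-4,4,5,5-tetramethyl-1,3,2-dioxaborolane | Cc1ccc(COc2cc(OCc3ccc(C)cc3)cc(B3OC(C)(C)C(C)(C)O3)c2)cc1 | intermediate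
4 | 3,5-bis[(4-methylbenzyl)oxy]phenol | Cc1ccc(COc2cc(O)cc(OCc3ccc(C)cc3)c2)cc1 | intermediate
5 | p-cresol (4-methylphenol) | Cc1ccc(O)cc1 | starting material
6 | 2,6-dibromo-4-methylphenol | Cc1cc(Br)c(O)c(Br)c1 | intermediate
7 | 2,6-dibromo-4-(dibromomethyl)phenol | Oc1c(Br)cc(C(Br)Br)cc1Br | intermediate
8 | 3,5-dibromo-4-hydroxybenzaldehyde | O=Cc1cc(Br)c(O)c(Br)c1 | intermediate
9 | 4-(benzyloxy)-3,5-dibromobenzaldehyde | O=Cc1cc(Br)c(OCc2ccccc2)c(Br)c1 | intermediate
10 | 3,4,5-tris(benzyloxy)benzaldehyde | O=Cc1cc(OCc2ccccc2)c(OCc2ccccc2)c(OCc2ccccc2)c1 | intermediate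
11 | racemic 2,2,2-trichloro-1-[3,4,5-tris(benzyloxy)phenyl]ethanol | OC(c1cc(OCc2ccccc2)c(OCc2ccccc2)c(OCc2ccccc2)c1)C(Cl)(Cl)Cl | intermediate
12 | racemic 2-{3,5-bis[(4-methylbenzyl)oxy]phenoxy}-2-[3,4,5-tris(benzyloxy)phenyl]acetic acid | OC(=O)C(Oc1cc(OCc2ccc(C)cc2)cc(OCc2ccc(C)cc2)c1)c1cc(OCc2ccccc2)c(OCc2ccccc2)c(OCc2ccccc2)c1 | intermediate
13 | racemic 4,6-bis[(4-methylbenzyl)oxy]-2-[3,4,5-tris(benzyloxy)phenyl]benzofuran-3(2H)-one | O=C1C(c2cc(OCc3ccccc3)c(OCc3ccccc3)c(OCc3ccccc3)c2)Oc2cc(OCc3ccc(C)cc3)cc(OCc3ccc(C)cc3)c12 | intermediate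
14 | 5,7-bis[(4-methylbenzyl)oxy]-2-[3,4,5-tris(benzyloxy)phenyl]-4-(trimethylsilyl)chroman-3-one (racemic diastereomer mixture) | O=C1C([Si](C)(C)C)c2c(OCc3ccc(C)cc3)cc(OCc3ccc(C)cc3)cc2OC1c1cc(OCc2ccccc2)c(OCc2ccccc2)c(OCc2ccccc2)c1 | intermediate
15 | racemic 5,7-bis[(4-methylbenzyl)oxy]-2-[3,4,5-tris(benzyloxy)phenyl]chroman-3-one | O=C1Cc2c(OCc3ccc(C)cc3)cc(OCc3ccc(C)cc3)cc2OC1c1cc(OCc2ccccc2)c(OCc2ccccc2)c(OCc2ccccc2)c1 | intermediate
16 | (2R,3R)-5,7-bis[(4-methylbenzyl)oxy]-2-[3,4,5-tris(benzyloxy)phenyl]chroman-3-ol | O[C@@H]1Cc2c(OCc3ccc(C)cc3)cc(OCc3ccc(C)cc3)cc2O[C@@H]1c1cc(OCc2ccccc2)c(OCc2ccccc2)c(OCc2ccccc2)c1 | intermediate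
17 | 4-(benzyloxy)-3,5-dimethoxybenzaldehyde | COc1cc(C=O)cc(OC)c1OCc1ccccc1 | intermediate
18 | 4-(benzyloxy)-3,5-dimethoxybenzoic acid | COc1cc(C(=O)O)cc(OC)c1OCc1ccccc1 | intermediate
19 | (2R,3R)-5,7-bis[(4-methylbenzyl)oxy]-2-[3,4,5-tris(benzyloxy)phenyl]chroman-3-yl 4-(benzyloxy)-3,5-dimethoxybenzoate | COc1cc(C(=O)O[C@@H]2Cc3c(OCc4ccc(C)cc4)cc(OCc4ccc(C)cc4)cc3O[C@@H]2c2cc(OCc3ccccc3)c(OCc3ccccc3)c(OCc3ccccc3)c2)cc(OC)c1OCc1ccccc1 | intermediate
20 | epigallocatechin 3-O-(3,5-di-O-methylgallate) | COc1cc(C(=O)O[C@@H]2Cc3c(O)cc(O)cc3O[C@@H]2c2cc(O)c(O)c(O)c2)cc(OC)c1O | target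

## Step count and risks

Total step count: 14. Longest linear sequence: 10 steps (5 → 8 → 9 → 10 → 11 → 12 → 13 → 15 → 16 → 19 → 20, that is steps 3 to 10, 13 and 14).

Steps most likely to fail:

Step 9 (ring expansion, proposed new step). The ketone of 13 is a hindered vinylogous carbonate and may add TMSCHN2 slowly. Its aromatic enol may be O-alkylated. Some migration of C2 would give the flavanone isomer. The fallback uses known chemistry, sets out from 12 and comes back at 15. Acid 12 is converted with (COCl)2 and catalytic DMF into 2-{3,5-bis[(4-methylbenzyl)oxy]phenoxy}-2-[3,4,5-tris(benzyloxy)phenyl]acetyl chloride F1. Excess CH2N2 in Et2O at 0 °C turns F1 into the diazoketone 1-diazo-3-{3,5-bis[(4-methylbenzyl)oxy]phenoxy}-3-[3,4,5-tris(benzyloxy)phenyl]propan-2-one F2. Rh2(OAc)4 (1 mol%) in CH2Cl2 then closes ring C directly by intramolecular aromatic substitution of the carbenoid at the ring A ortho carbon to give 15, the established entry to chroman-3-ones from aryloxy diazoketones. This bypasses the benzofuranone altogether.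

Step 10 (dynamic kinetic reduction, proposed new step). Epimerisation at C2 may be too slow relative to reduction, or enolisation may run mainly towards C4, which would lower ee or dr. The sense of induction assigned to the (R,R) complex rests on analogy and is the least secure stereochemical call in the route; if it is opposite, the (S,S) complex is used. The fallback uses known chemistry, sets out from 15 and comes back at 16. LiBH(s-Bu)3 in THF at −78 °C reduces 15 anti to ring B to the racemic 2,3-cis alcohol, racemic cis-5,7-bis[(4-methylbenzyl)oxy]-2-[3,4,5-tris(benzyloxy)phenyl]chroman-3-ol F3. Esterification with (S)-2-methoxy-2-phenylacetic acid (EDC·HCl, DMAP) gives the diastereomeric esters (2R,3R)-chroman-3-yl (S)-2-methoxy-2-phenylacetate F4 and (2S,3S)-chroman-3-yl (S)-2-methoxy-2-phenylacetate F5, which are separated by chromatography or crystallisation and assigned by NMR. Mild methanolysis of F4 (K2CO3, MeOH/THF, rt) returns 16. This classical resolution costs half the material but needs no new reaction.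

Step 5 (double Pd etherification). Hydrodebromination through β-hydride elimination from the palladium benzyloxide, or incomplete second coupling next to the aldehyde, may limit the yield. The fallback uses known chemistry, sets out from 8 and comes back at 10. Copper-mediated hydrolysis of both aryl bromides of 8 (Cu powder, aqueous NaOH, reflux, argon, the method used for 5-bromovanillin) gives 3,4,5-trihydroxybenzaldehyde F6. Perbenzylation of F6 (BnBr, K2CO3, DMF, 60 °C) gives 10. Compound 9 is then needed only for ring D.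

## Further compounds

F1 | step 9 | 2-{3,5-bis[(4-methylbenzyl)oxy]phenoxy}-2-[3,4,5-tris(benzyloxy)phenyl]acetyl chloride (racemic) | ClC(=O)C(Oc1cc(OCc2ccc(C)cc2)cc(OCc2ccc(C)cc2)c1)c1cc(OCc2ccccc2)c(OCc2ccccc2)c(OCc2ccccc2)c1
F2 | step 9 | 1-diazo-3-{3,5-bis[(4-methylbenzyl)oxy]phenoxy}-3-[3,4,5-tris(benzyloxy)phenyl]propan-2-one (racemic) | [N-]=[N+]=CC(=O)C(Oc1cc(OCc2ccc(C)cc2)cc(OCc2ccc(C)cc2)c1)c1cc(OCc2ccccc2)c(OCc2ccccc2)c(OCc2ccccc2)c1
F3 | step 10 | racemic cis-5,7-bis[(4-methylbenzyl)oxy]-2-[3,4,5-tris(benzyloxy)phenyl]chroman-3-ol (both enantiomers) | O[C@@H]1Cc2c(OCc3ccc(C)cc3)cc(OCc3ccc(C)cc3)cc2O[C@@H]1c1cc(OCc2ccccc2)c(OCc2ccccc2)c(OCc2ccccc2)c1.O[C@H]1Cc2c(OCc3ccc(C)cc3)cc(OCc3ccc(C)cc3)cc2O[C@H]1c1cc(OCc2ccccc2)c(OCc2ccccc2)c(OCc2ccccc2)c1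
F4 | step 10 | (2R,3R)-5,7-bis[(4-methylbenzyl)oxy]-2-[3,4,5-tris(benzyloxy)phenyl]chroman-3-yl (S)-2-methoxy-2-phenylacetate | CO[C@H](C(=O)O[C@@H]1Cc2c(OCc3ccc(C)cc3)cc(OCc3ccc(C)cc3)cc2O[C@@H]1c1cc(OCc2ccccc2)c(OCc2ccccc2)c(OCc2ccccc2)c1)c1ccccc1
F5 | step 10 | (2S,3S)-5,7-bis[(4-methylbenzyl)oxy]-2-[3,4,5-tris(benzyloxy)phenyl]chroman-3-yl (S)-2-methoxy-2-phenylacetate | CO[C@H](C(=O)O[C@H]1Cc2c(OCc3ccc(C)cc3)cc(OCc3ccc(C)cc3)cc2O[C@H]1c1cc(OCc2ccccc2)c(OCc2ccccc2)c(OCc2ccccc2)c1)c1ccccc1
F6 | step 5 | 3,4,5-trihydroxybenzaldehyde | O=Cc1cc(O)c(O)c(O)c1
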